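Ring B is treated as the aromatised form of a 4-(aryloxycarbonyl)-5-methylcyclohexane-1,3-dione: its 2'-OH and 4'-OH are the two former carbonyls, and C6' with its methyl is a former crotonate β-carbon. Disconnecting C1'–C6' and C3'–C4' leaves the acetoacetate and the crotonate of the ring A phenol. One Michael–Claisen operation joins them, closes ring B and delivers the hindered A–B depside ester already in place, because that ester was made from unhindered acetoacetic acid. The expelled aryloxide is the ring A phenol itself, which also serves as the base. Bromine-mediated dehydrogenation then gives the AB depside, and ring C arrives by a classical benzyl-protected orsellinoylation.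

Key step: step 6

Remarks on the chemistry
- The target has no stereogenic element, so no enantiocontrol is required. The only stereocentre on the way is C6' of 11; it forms racemic, is written without a descriptor, and is erased in step 7.
- 11 is written as its ester-conjugated enol; it should equilibrate with the vinylogous-acid (1,3-dione enol) tautomers.
- Locants: unprimed = ring A, primed = ring B, double-primed = ring C.
- Design of the annulation: 7 and 9 are esters of the same phenol 4, and the base is NaH plus a sub-stoichiometric charge of 4 (its sodium aryloxide). Free aryloxide is thus present from the start and remains to the end, although the acidic product binds one equivalent of base. No foreign nucleophile is introduced, and the 4 released from 9 is recovered for reuse.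
- The E/Z purity of crotonyl chloride is immaterial, since the alkene carbons become sp3 and then aromatic.

Step 1
Reactants: 1 methyl orsellinate (methyl 2,4-dihydroxy-6-methylbenzoate)
Product: 2 methyl 4-(benzyloxy)-2-hydroxy-6-methylbenzoate
Conditions: BnBr (1.05 equiv), K2CO3, acetone, reflux
Reagents that add atoms: benzyl bromide, BrCc1ccccc1
Why: Williamson etherification should take place only at the 4-OH, because the 2-OH is hydrogen-bonded to the ester carbonyl and therefore less acidic and less nucleophilic under mild carbonate conditions.

Step 2
Reactants: 2 methyl 4-(benzyloxy)-2-hydroxy-6-methylbenzoate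
Product: 3 methyl 4-(benzyloxy)-2-methoxy-6-methylbenzoate
Conditions: MeI (3 equiv), K2CO3, DMF, 50 °C
Reagents that add atoms: iodomethane, CI
Why: Williamson O-methylation under more forcing conditions (dipolar solvent, excess MeI) should alkylate the chelated phenol, the only remaining acidic site.

Step 3
Reactants: 3 methyl 4-(benzyloxy)-2-methoxy-6-methylbenzoate
Product: 4 methyl 4-hydroxy-2-methoxy-6-methylbenzoate
Conditions: H2 (1 atm), 10% Pd/C, EtOAc–MeOH, rt
Reagents that add atoms: none
Why: Catalytic hydrogenolysis cleaves the benzyl aryl ether and leaves the methyl ester and methyl ether untouched.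

Step 4
Reactants: 4 methyl 4-hydroxy-2-methoxy-6-methylbenzoate; 5 2,2,6-trimethyl-4H-1,3-dioxin-4-one
Product: 7 methyl 4-(acetoacetyloxy)-2-methoxy-6-methylbenzoate, via acetylketene 6 (not isolated)
Conditions: 5 (1.3 equiv), xylene, 130 °C, acetone distilled off
Reagents that add atoms: none
Why: Retro-hetero-Diels–Alder fragmentation of the dioxinone gives acetone and acetylketene, which the phenol O–H traps to give the aryl acetoacetate (acylketene acetoacetylation) without any base or coupling agent.

Step 5
Reactants: 4 methyl 4-hydroxy-2-methoxy-6-methylbenzoate; 8 (E)-crotonyl chloride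
Product: 9 methyl 4-[(E)-but-2-enoyloxy]-2-methoxy-6-methylbenzoate
Conditions: pyridine, CH2Cl2, 0 °C to rt
Reagents that add atoms: none
Why: O-acylation of the phenol with an acid chloride; pyridine is too weak a base to form vinylketene from the acyl chloride, so the conjugated E-enoate should be kept.

Step 6
Reactants: 7 methyl 4-(acetoacetyloxy)-2-methoxy-6-methylbenzoate; 9 methyl 4-[(E)-but-2-enoyloxy]-2-methoxy-6-methylbenzoate
Product: 11 rac-methyl 4-[(2-hydroxy-6-methyl-4-oxocyclohex-1-ene-1-carbonyl)oxy]-2-methoxy-6-methylbenzoate, via Michael adduct 10 (not isolated)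
Conditions: NaH (1.3 equiv), 4 (0.3 equiv), THF, 0 °C; then 9 (1.1 equiv), 15-crown-5 (cat.), 60 °C; cold 1 M HCl; 11 separated from recovered 4 by NaHCO3 extraction
Reagents that add atoms: none
Why: The sodium enolate of 7 adds through C2 to the β-carbon of 9 (C1'–C6'), the transient ester enolate is quenched by the acidic C1'–H, and the small equilibrium share of the methyl-ketone enolate then attacks the activated aryl ester carbonyl (C3'–C4') and expels the aryloxide of 4, which deprotonates the product to an inert β-diketonate. The closest known reaction type is the base-mediated Michael–Claisen condensation of acetoacetic esters with crotonic esters to dihydroorsellinates, here run with aryl esters and a non-nucleophilic base. Ring B closes in a 6-(enolexo)-exo-trig acyl substitution; every other C-closure would need a four-membered ring. The single new stereocentre, C6', is formed without control, so 11 is a racemate, and the centre is erased in step 7. The step needs C- over O-acylation: O-closure to the six-membered enol lactone is reversible because the aryloxide of 4 (added at the start and released later) reopens it, whereas the diketonate, by far the weakest base in the flask, is a sink. It also needs intact ester identity: both partners carry the same aryloxide as their only leaving group and no other oxygen nucleophile is present, so every acyl exchange, including return of any acetylketene shed by 7, is degenerate.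

Step 7
Reactants: 11 rac-methyl 4-[(2-hydroxy-6-methyl-4-oxocyclohex-1-ene-1-carbonyl)oxy]-2-methoxy-6-methylbenzoate
Product: 13 methyl 4-[(2,4-dihydroxy-6-methylbenzoyl)oxy]-2-methoxy-6-methylbenzoate, via 3'-bromo dione 12 (not isolated)
Conditions: Br2 (1.0 equiv), DMF, 0 °C; then 80 °C
Reagents that add atoms: none
Why: Halogenation–dehydrohalogenation aromatisation of a cyclohexane-1,3-dione: the enol is brominated far faster than ring A, and loss of HBr followed by tautomerisation should give the resorcinol ring under acidic conditions that leave both esters intact.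

Step 8
Reactants: 1 methyl orsellinate
Product: 14 methyl 2,4-bis(benzyloxy)-6-methylbenzoate
Conditions: BnBr (2.5 equiv), K2CO3, DMF, 70 °C
Reagents that add atoms: benzyl bromide, BrCc1ccccc1
Why: Exhaustive Williamson etherification; excess halide in warm DMF should also alkylate the chelated 2-OH.

Step 9
Reactants: 14 methyl 2,4-bis(benzyloxy)-6-methylbenzoate
Product: 15 2,4-bis(benzyloxy)-6-methylbenzoic acid
Conditions: KOH (5 equiv), DMSO–H2O, 90 °C; then 1 M HCl
Reagents that add atoms: potassium hydroxide, [K+].[OH-]
Why: Saponification of the di-ortho-substituted ester with poorly solvated hydroxide in DMSO; the benzyl ethers are stable to base.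

Step 10
Reactants: 13 methyl 4-[(2,4-dihydroxy-6-methylbenzoyl)oxy]-2-methoxy-6-methylbenzoate; 15 2,4-bis(benzyloxy)-6-methylbenzoic acid
Product: 17 methyl 4-[(4-{[2,4-bis(benzyloxy)-6-methylbenzoyl]oxy}-2-hydroxy-6-methylbenzoyl)oxy]-2-methoxy-6-methylbenzoate, via mixed trifluoroacetic anhydride 16 (not isolated)
Conditions: TFAA, toluene, rt; aq. NaHCO3 work-up
Reagents that add atoms: none
Why: Mixed-anhydride esterification, the classical depside coupling: the electron-rich hindered acid reacts through an acylium-like mixed anhydride, and only the free 4'-OH should be acylated because the 2'-OH is chelated to the A–B ester carbonyl.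

Step 11
Reactants: 17 methyl 4-[(4-{[2,4-bis(benzyloxy)-6-methylbenzoyl]oxy}-2-hydroxy-6-methylbenzoyl)oxy]-2-methoxy-6-methylbenzoate
Product: 18 methyl 4-({4-[(2,4-dihydroxy-6-methylbenzoyl)oxy]-2-hydroxy-6-methylbenzoyl}oxy)-2-methoxy-6-methylbenzoate (CNP0503951.0)
Conditions: H2 (1 atm), 10% Pd/C, EtOAc, rt
Reagents that add atoms: none
Why: Neutral catalytic hydrogenolysis of the two benzyl aryl ethers; the aryl esters and the methyl ester are not reduced, and no base or acid is present to scramble the depside links.

Compound list
1 | methyl orsellinate (methyl 2,4-dihydroxy-6-methylbenzoate) | COC(=O)c1c(C)cc(O)cc1O | starting material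
2 | methyl 4-(benzyloxy)-2-hydroxy-6-methylbenzoate | COC(=O)c1c(C)cc(OCc2ccccc2)cc1O | intermediate
3 | methyl 4-(benzyloxy)-2-methoxy-6-methylbenzoate | COC(=O)c1c(C)cc(OCc2ccccc2)cc1OC | intermediate
4 | methyl 4-hydroxy-2-methoxy-6-methylbenzoate (ring A phenol) | COC(=O)c1c(C)cc(O)cc1OC | intermediate
5 | 2,2,6-trimethyl-4H-1,3-dioxin-4-one | CC1=CC(=O)OC(C)(C)O1 | starting material
6 | acetylketene (formed in the flask, not isolated) | CC(=O)C=C=O | intermediate
7 | methyl 4-(acetoacetyloxy)-2-methoxy-6-methylbenzoate | COC(=O)c1c(C)cc(OC(=O)CC(C)=O)cc1OC | intermediate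
8 | (E)-crotonyl chloride | C/C=C/C(=O)Cl | starting material
9 | methyl 4-[(E)-but-2-enoyloxy]-2-methoxy-6-methylbenzoate | COC(=O)c1c(C)cc(OC(=O)/C=C/C)cc1OC | intermediate
10 | bis[3-methoxy-4-(methoxycarbonyl)-5-methylphenyl] 2-acetyl-3-methylpentanedioate (Michael adduct, diastereomer mixture, not isolated) | COC(=O)c1c(C)cc(OC(=O)C(C(C)=O)C(C)CC(=O)Oc2cc(C)c(C(=O)OC)c(OC)c2)cc1OC | intermediate
11 | rac-methyl 4-[(2-hydroxy-6-methyl-4-oxocyclohex-1-ene-1-carbonyl)oxy]-2-methoxy-6-methylbenzoate (dihydro-AB dione, ester-conjugated enol, racemic at C6') | COC(=O)c1c(C)cc(OC(=O)C2=C(O)CC(=O)CC2C)cc1OC | intermediate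
12 | methyl 4-[(3-bromo-2-hydroxy-6-methyl-4-oxocyclohex-1-ene-1-carbonyl)oxy]-2-methoxy-6-methylbenzoate (3'-bromo dione, racemic diastereomer mixture, not isolated) | COC(=O)c1c(C)cc(OC(=O)C2=C(O)C(Br)C(=O)CC2C)cc1OC | intermediate
13 | methyl 4-[(2,4-dihydroxy-6-methylbenzoyl)oxy]-2-methoxy-6-methylbenzoate (AB depside) | COC(=O)c1c(C)cc(OC(=O)c2c(C)cc(O)cc2O)cc1OC | intermediate
14 | methyl 2,4-bis(benzyloxy)-6-methylbenzoate | COC(=O)c1c(C)cc(OCc2ccccc2)cc1OCc1ccccc1 | intermediate
15 | 2,4-bis(benzyloxy)-6-methylbenzoic acid | OC(=O)c1c(C)cc(OCc2ccccc2)cc1OCc1ccccc1 | intermediate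
16 | 2,4-bis(benzyloxy)-6-methylbenzoic trifluoroacetic anhydride (not isolated) | O=C(OC(=O)C(F)(F)F)c1c(C)cc(OCc2ccccc2)cc1OCc1ccccc1 | intermediate
17 | methyl 4-[(4-{[2,4-bis(benzyloxy)-6-methylbenzoyl]oxy}-2-hydroxy-6-methylbenzoyl)oxy]-2-methoxy-6-methylbenzoate | COC(=O)c1c(C)cc(OC(=O)c2c(C)cc(OC(=O)c3c(C)cc(OCc4ccccc4)cc3OCc3ccccc3)cc2O)cc1OC | intermediate
18 | methyl 4-({4-[(2,4-dihydroxy-6-methylbenzoyl)oxy]-2-hydroxy-6-methylbenzoyl}oxy)-2-methoxy-6-methylbenzoate (CNP0503951.0) | COC(=O)c1c(C)cc(OC(=O)c2c(C)cc(OC(=O)c3c(C)cc(O)cc3O)cc2O)cc1OC | target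

Total step count: 11
Longest linear sequence: 8 steps (steps 1, 2, 3, 4, 6, 7, 10, 11)

Steps most likely to fail

1. Step 6. The sequence may stop after the conjugate addition at the O-cyclised enol lactone. Alternatively, the acetoacetate may shed aryloxide and self-condense through acetylketene before the slow addition to the β-substituted enoate occurs. Fallback: the A–B ester is made by classical depside coupling instead of ring construction. It sets out from phenol 4 and acid 15. These are condensed with TFAA in toluene at rt, through anhydride 16, to give methyl 4-{[2,4-bis(benzyloxy)-6-methylbenzoyl]oxy}-2-methoxy-6-methylbenzoate F1. Hydrogenolysis of F1 (H2, Pd/C, EtOAc) should then give the AB depside, so the fallback rejoins the route at 13.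

2. Step 7. With one equivalent of bromine, loss of HBr may be incomplete, or the newly formed, electron-rich resorcinol ring may be brominated further, giving mixtures. Fallback: over-oxidise on purpose and then reduce. It sets out from 11, which is treated with Br2 (3 equiv) in AcOH at rt to aromatise and brominate exhaustively, giving methyl 4-[(3,5-dibromo-2,4-dihydroxy-6-methylbenzoyl)oxy]-2-methoxy-6-methylbenzoate F2. Hydrogenolytic debromination (H2, Pd/C, Et3N, EtOAc) should then give 13, where the route is rejoined. Any bromine that enters ring A would be removed in the same hydrogenolysis.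

3. Step 10. Under the strongly acidic mixed-anhydride conditions the 4'-OH may be capped as its trifluoroacetate, acylation may extend to the 2'-OH, or the A–B ester may undergo acid-promoted acyl transfer. Fallback: activate the acid separately and couple under basic conditions. It sets out from 15, which is converted with oxalyl chloride and catalytic DMF in CH2Cl2 into 2,4-bis(benzyloxy)-6-methylbenzoyl chloride F3. F3 is then added to 13 and K2CO3 (1 equiv) in acetone. Only the more acidic, unchelated 4'-phenoxide should form and be acylated, giving 17, where the route is rejoined.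

Further compounds
F1 | step 6 | methyl 4-{[2,4-bis(benzyloxy)-6-methylbenzoyl]oxy}-2-methoxy-6-methylbenzoate | COC(=O)c1c(C)cc(OC(=O)c2c(C)cc(OCc3ccccc3)cc2OCc2ccccc2)cc1OC
F2 | step 7 | methyl 4-[(3,5-dibromo-2,4-dihydroxy-6-methylbenzoyl)oxy]-2-methoxy-6-methylbenzoate | COC(=O)c1c(C)cc(OC(=O)c2c(C)c(Br)c(O)c(Br)c2O)cc1OC
F3 | step 10 | 2,4-bis(benzyloxy)-6-methylbenzoyl chloride | O=C(Cl)c1c(C)cc(OCc2ccccc2)cc1OCc1ccccc1
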